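**Retrosynthetic overview**

1. Numbering: the central benzene is ring A with carbons C1 to C6; C1 carries the methide carbon C7, C2 carries ring B (2,4-dihydroxyphenyl), C5 carries the hydroxymethyl carbon C10 and C6 carries the alkyne carbon C8.
2. Selaginellin F (30) comes from triaryl carbinol 27 by desilylation, MOM cleavage and loss of water; 27 comes from methyl ester 22 (ester carbon = C7) and two equivalents of a 4-silyloxyphenyllithium.
3. 22 comes from a Suzuki coupling at C2 between triflate 17 and ring B boronate 21; the C2 oxygen of 17 is a former MOM ether.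
4. The strategy rests on the adjacent carbons C1 and C6 of ring A, which bear C7 and C8 and lie between C2 (held as oxygen) and C5 (CH2OH). Both C–C bonds are made in one aryne step: chloroarene 3 + acetylide of 8 + CO2 give acid 13.
5. No ring is built in the route; ring A, ring B, the alkyne-arm phenol ring and the two C7 aryl rings all come from commercial benzenes (1, 18, 4, 23).

Key step: step 6

Remark: the target has no stereocentre, and the exocyclic C7 double bond ends in a symmetrical cyclohexadienone, so no double-bond geometry has to be set.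

**Route**

Step 1
Reactants: 1 2-chloro-4-hydroxybenzaldehyde
Product: 2 2-chloro-4-(methoxymethoxy)benzaldehyde
Conditions: MOMCl, i-Pr2NEt, CH2Cl2, 0 °C to rt
Reagents that add atoms: chloromethyl methyl ether, COCCl
Why: Williamson-type O-alkylation of the acidic para-formyl phenol under amine base gives the MOM acetal that later acidifies C1–H of ring A and steers the aryne.

Step 2
Reactants: 2 2-chloro-4-(methoxymethoxy)benzaldehyde
Product: 3 [2-chloro-4-(methoxymethoxy)phenyl]methanol
Conditions: NaBH4, MeOH, 0 °C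
Reagents that add atoms: none
Why: Carbonyl hydride reduction with NaBH4 converts the aldehyde into the benzylic alcohol and leaves the aryl chloride and the MOM acetal untouched.

Step 3
Reactants: 4 4-iodophenol
Product: 5 (4-iodophenoxy)triisopropylsilane
Conditions: i-Pr3SiCl, imidazole, DMF, rt
Reagents that add atoms: triisopropylsilyl chloride, CC(C)[Si](Cl)(C(C)C)C(C)C
Why: Imidazole-promoted O-silylation gives a bulky aryl silyl ether that should withstand amide bases and acetylide chemistry.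

Step 4
Reactants: 5 (4-iodophenoxy)triisopropylsilane; 6 trimethylsilylacetylene
Product: 7 triisopropyl{4-[(trimethylsilyl)ethynyl]phenoxy}silane
Conditions: PdCl2(PPh3)2 (2 mol %), CuI (4 mol %), Et3N, THF, rt
Reagents that add atoms: none
Why: Sonogashira coupling of the aryl iodide should proceed at room temperature through oxidative addition to zerovalent palladium and transmetalation from the copper acetylide.

Step 5
Reactants: 7 triisopropyl{4-[(trimethylsilyl)ethynyl]phenoxy}silane
Product: 8 (4-ethynylphenoxy)triisopropylsilane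
Conditions: K2CO3 (0.2 equiv), MeOH–THF, 0 °C to rt
Reagents that add atoms: none
Why: Methoxide-mediated protodesilylation cleaves the alkynyl C–Si bond much faster than the hindered aryl O–Si bond and frees the terminal alkyne.

Step 6
Reactants: 3 [2-chloro-4-(methoxymethoxy)phenyl]methanol; 8 (4-ethynylphenoxy)triisopropylsilane (1.5 equiv); 9 carbon dioxide
Product: 13 3-(hydroxymethyl)-6-(methoxymethoxy)-2-{[4-(triisopropylsilyloxy)phenyl]ethynyl}benzoic acid, via lithium acetylide 10 (not isolated), via aryne lithium alkoxide 11 (not isolated), via aryllithium 12 (not isolated)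
Conditions: lithium 2,2,6,6-tetramethylpiperidide (4 equiv, from n-BuLi and 2,2,6,6-tetramethylpiperidine), THF–pentane, −78 °C to rt; then CO2 gas, −78 °C to rt; aq HCl to pH 4, 0 °C
Reagents that add atoms: none
Why: The amide first forms the benzylic alkoxide and lithium acetylide 10, then removes C1–H, the only proton ortho to chlorine and the most acidic one because it lies between Cl and OMOM, and loss of LiCl on warming gives the C1≡C6 aryne 11. The acetylide adds at C6 and the resulting C1 aryllithium 12, chelated by the neighbouring MOM oxygen, is carboxylated by CO2; this is the known base-mediated alkynylation of chloroarenes through arynes with electrophilic interception of the aryllithium, closed here by the classical carboxylation of an aryne-derived aryllithium. No ring is closed and no stereocentre is formed. The step needs attack at C6 and not at C1, and the inductively withdrawing C2 oxygen secures this by making the distal aryne carbon the electrophilic one and by stabilising the negative charge that develops at C1, while the lithium alkoxide on the C5 benzylic carbon can deliver the acetylide to the neighbouring C6 and cannot be deprotonated at its benzylic carbon. The hindered amide should not add to the aryne, and the excess of amide and acetylide should keep 12 metalated until the CO2 quench.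

Step 7
Reactants: 13 3-(hydroxymethyl)-6-(methoxymethoxy)-2-{[4-(triisopropylsilyloxy)phenyl]ethynyl}benzoic acid
Product: 14 methyl 3-(hydroxymethyl)-6-(methoxymethoxy)-2-{[4-(triisopropylsilyloxy)phenyl]ethynyl}benzoate
Conditions: Me3SiCHN2, toluene–MeOH, 0 °C to rt
Reagents that add atoms: (trimethylsilyl)diazomethane, C[Si](C)(C)C=[N+]=[N-]
Why: Diazoalkane esterification methylates the carboxylic acid under neutral conditions that spare the alcohol, the acetal and the alkyne and that are insensitive to the two ortho substituents.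

Step 8
Reactants: 14 methyl 3-(hydroxymethyl)-6-(methoxymethoxy)-2-{[4-(triisopropylsilyloxy)phenyl]ethynyl}benzoate
Product: 15 methyl 3-{[(tert-butyldiphenylsilyl)oxy]methyl}-6-(methoxymethoxy)-2-{[4-(triisopropylsilyloxy)phenyl]ethynyl}benzoate
Conditions: t-BuPh2SiCl, imidazole, DMF, rt
Reagents that add atoms: tert-butyldiphenylsilyl chloride, CC(C)(C)[Si](Cl)(c1ccccc1)c1ccccc1
Why: O-Silylation of the primary benzylic alcohol as an acid-stable silyl ether blocks hydroxyl addition to the neighbouring alkyne in the later base-mediated and palladium-mediated steps.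

Step 9
Reactants: 15 methyl 3-{[(tert-butyldiphenylsilyl)oxy]methyl}-6-(methoxymethoxy)-2-{[4-(triisopropylsilyloxy)phenyl]ethynyl}benzoate
Product: 16 methyl 3-{[(tert-butyldiphenylsilyl)oxy]methyl}-6-hydroxy-2-{[4-(triisopropylsilyloxy)phenyl]ethynyl}benzoate
Conditions: HCl (1.25 M in MeOH), THF, 0 °C to rt
Reagents that add atoms: none
Why: Acid-catalysed acetal exchange with methanol cleaves the aryl MOM ether, assisted by the ortho ester, while the aryl triisopropylsilyl ether and the tert-butyldiphenylsilyl ether should be stable to dilute acid at room temperature.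

Step 10
Reactants: 16 methyl 3-{[(tert-butyldiphenylsilyl)oxy]methyl}-6-hydroxy-2-{[4-(triisopropylsilyloxy)phenyl]ethynyl}benzoate
Product: 17 methyl 3-{[(tert-butyldiphenylsilyl)oxy]methyl}-6-{[(trifluoromethyl)sulfonyl]oxy}-2-{[4-(triisopropylsilyloxy)phenyl]ethynyl}benzoate
Conditions: Tf2O, pyridine, CH2Cl2, 0 °C
Reagents that add atoms: trifluoromethanesulfonic anhydride, O=S(=O)(OS(=O)(=O)C(F)(F)F)C(F)(F)F
Why: O-Sulfonylation of the salicylate-type phenol gives an aryl triflate that the ortho ester activates for oxidative addition.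

Step 11
Reactants: 18 4-bromoresorcinol
Product: 19 1-bromo-2,4-bis(methoxymethoxy)benzene
Conditions: MOMCl (2.5 equiv), i-Pr2NEt, CH2Cl2, 0 °C to rt
Reagents that add atoms: chloromethyl methyl ether, COCCl
Why: Williamson-type O-alkylation of both phenols under amine base gives the bis-MOM ether.

Step 12
Reactants: 19 1-bromo-2,4-bis(methoxymethoxy)benzene
Product: 21 2-[2,4-bis(methoxymethoxy)phenyl]-4,4,5,5-tetramethyl-1,3,2-dioxaborolane, via aryllithium 20 (not isolated)
Conditions: n-BuLi, THF, −78 °C; then 2-isopropoxy-4,4,5,5-tetramethyl-1,3,2-dioxaborolane, −78 °C to rt; H2O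
Reagents that add atoms: 2-isopropoxy-4,4,5,5-tetramethyl-1,3,2-dioxaborolane, CC(C)OB1OC(C)(C)C(C)(C)O1
Why: Bromine–lithium exchange at low temperature gives an aryllithium stabilised by the ortho MOM oxygen, and borylation by the isopropoxy pinacol borate gives the pinacol boronate.

Step 13
Reactants: 17 methyl 3-{[(tert-butyldiphenylsilyl)oxy]methyl}-6-{[(trifluoromethyl)sulfonyl]oxy}-2-{[4-(triisopropylsilyloxy)phenyl]ethynyl}benzoate; 21 2-[2,4-bis(methoxymethoxy)phenyl]-4,4,5,5-tetramethyl-1,3,2-dioxaborolane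
Product: 22 methyl 4-{[(tert-butyldiphenylsilyl)oxy]methyl}-2',4'-bis(methoxymethoxy)-3-{[4-(triisopropylsilyloxy)phenyl]ethynyl}biphenyl-2-carboxylate
Conditions: Pd(OAc)2 (5 mol %), SPhos (10 mol %), K3PO4, toluene–H2O (10:1), 80 °C
Reagents that add atoms: none
Why: Suzuki–Miyaura coupling of the ester-activated triflate with the arylboronate forms the bond between C2 of ring A and ring B, which has only one ortho substituent on each partner, and should leave the silyl ethers and the internal alkyne alone.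

Step 14
Reactants: 23 4-bromophenol
Product: 24 (4-bromophenoxy)(tert-butyl)dimethylsilane
Conditions: t-BuMe2SiCl, imidazole, DMF, rt
Reagents that add atoms: tert-butyldimethylsilyl chloride, CC(C)(C)[Si](C)(C)Cl
Why: Imidazole-promoted O-silylation masks the phenol so that the bromide can undergo bromine–lithium exchange.

Step 15
Reactants: 24 (4-bromophenoxy)(tert-butyl)dimethylsilane (3.5 equiv); 22 methyl 4-{[(tert-butyldiphenylsilyl)oxy]methyl}-2',4'-bis(methoxymethoxy)-3-{[4-(triisopropylsilyloxy)phenyl]ethynyl}biphenyl-2-carboxylate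
Product: 27 {4-{[(tert-butyldiphenylsilyl)oxy]methyl}-2',4'-bis(methoxymethoxy)-3-{[4-(triisopropylsilyloxy)phenyl]ethynyl}biphenyl-2-yl}bis[4-(tert-butyldimethylsilyloxy)phenyl]methanol, via aryllithium 25 (not isolated), via diaryl ketone 26 (not isolated)
Conditions: n-BuLi (3.3 equiv), THF, −78 °C; then 22, −78 to 0 °C; H2O, −20 °C
Reagents that add atoms: none
Why: Double addition of the aryllithium to the methyl ester, through the more electrophilic diaryl ketone, should give the triaryl carbinol because the slim alkynyl group at C6 leaves one flank of the carbonyl open, and the cold quench keeps the tertiary alkoxide from adding to the alkyne.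

Step 16
Reactants: 27 {4-{[(tert-butyldiphenylsilyl)oxy]methyl}-2',4'-bis(methoxymethoxy)-3-{[4-(triisopropylsilyloxy)phenyl]ethynyl}biphenyl-2-yl}bis[4-(tert-butyldimethylsilyloxy)phenyl]methanol
Product: 30 selaginellin F, via desilylated carbinol 28 (not isolated), via bis-MOM quinone methide 29 (not isolated)
Conditions: Bu4NF (8 equiv), AcOH (8 equiv), THF, 0 °C to rt; aqueous work-up; then HCl (1.25 M in MeOH), rt; NaHCO3 to pH 6
Reagents that add atoms: none
Why: Acetic acid-buffered fluoride cleaves the four silyl ethers without free alkoxides that could add to the alkyne, and methanolic HCl then ionises the 4-hydroxyphenyl carbinol to the quinone methide (fuchsone-type dehydration) and removes both MOM acetals by acetal exchange.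

**Compound list**

1 | 2-chloro-4-hydroxybenzaldehyde | O=Cc1ccc(O)cc1Cl | starting material
2 | 2-chloro-4-(methoxymethoxy)benzaldehyde | O=Cc1ccc(OCOC)cc1Cl | intermediate
3 | [2-chloro-4-(methoxymethoxy)phenyl]methanol | OCc1ccc(OCOC)cc1Cl | intermediate
4 | 4-iodophenol | Oc1ccc(I)cc1 | starting material
5 | (4-iodophenoxy)triisopropylsilane | CC(C)[Si](Oc1ccc(I)cc1)(C(C)C)C(C)C | intermediate
6 | trimethylsilylacetylene | C#C[Si](C)(C)C | starting material
7 | triisopropyl{4-[(trimethylsilyl)ethynyl]phenoxy}silane | C[Si](C)(C)C#Cc1ccc(O[Si](C(C)C)(C(C)C)C(C)C)cc1 | intermediate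
8 | (4-ethynylphenoxy)triisopropylsilane | C#Cc1ccc(O[Si](C(C)C)(C(C)C)C(C)C)cc1 | intermediate
9 | carbon dioxide | O=C=O | starting material
10 | lithium {[4-(triisopropylsilyloxy)phenyl]ethynide} | [Li]C#Cc1ccc(O[Si](C(C)C)(C(C)C)C(C)C)cc1 | intermediate
11 | lithium [2,3-didehydro-4-(methoxymethoxy)phenyl]methoxide (C1≡C6 aryne of ring A) | [Li]OCC1=CC=C(OCOC)C#C1 | intermediate
12 | lithium {3-lithio-4-(methoxymethoxy)-2-{[4-(triisopropylsilyloxy)phenyl]ethynyl}phenyl}methoxide | [Li]OCc1ccc(OCOC)c([Li])c1C#Cc1ccc(O[Si](C(C)C)(C(C)C)C(C)C)cc1 | intermediate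
13 | 3-(hydroxymethyl)-6-(methoxymethoxy)-2-{[4-(triisopropylsilyloxy)phenyl]ethynyl}benzoic acid | OCc1ccc(OCOC)c(C(=O)O)c1C#Cc1ccc(O[Si](C(C)C)(C(C)C)C(C)C)cc1 | intermediate
14 | methyl 3-(hydroxymethyl)-6-(methoxymethoxy)-2-{[4-(triisopropylsilyloxy)phenyl]ethynyl}benzoate | COC(=O)c1c(OCOC)ccc(CO)c1C#Cc1ccc(O[Si](C(C)C)(C(C)C)C(C)C)cc1 | intermediate
15 | methyl 3-{[(tert-butyldiphenylsilyl)oxy]methyl}-6-(methoxymethoxy)-2-{[4-(triisopropylsilyloxy)phenyl]ethynyl}benzoate | COC(=O)c1c(OCOC)ccc(CO[Si](c2ccccc2)(c2ccccc2)C(C)(C)C)c1C#Cc1ccc(O[Si](C(C)C)(C(C)C)C(C)C)cc1 | intermediate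
16 | methyl 3-{[(tert-butyldiphenylsilyl)oxy]methyl}-6-hydroxy-2-{[4-(triisopropylsilyloxy)phenyl]ethynyl}benzoate | COC(=O)c1c(O)ccc(CO[Si](c2ccccc2)(c2ccccc2)C(C)(C)C)c1C#Cc1ccc(O[Si](C(C)C)(C(C)C)C(C)C)cc1 | intermediate
17 | methyl 3-{[(tert-butyldiphenylsilyl)oxy]methyl}-6-{[(trifluoromethyl)sulfonyl]oxy}-2-{[4-(triisopropylsilyloxy)phenyl]ethynyl}benzoate | COC(=O)c1c(OS(=O)(=O)C(F)(F)F)ccc(CO[Si](c2ccccc2)(c2ccccc2)C(C)(C)C)c1C#Cc1ccc(O[Si](C(C)C)(C(C)C)C(C)C)cc1 | intermediate
18 | 4-bromoresorcinol | Oc1ccc(Br)c(O)c1 | starting material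
19 | 1-bromo-2,4-bis(methoxymethoxy)benzene | COCOc1ccc(Br)c(OCOC)c1 | intermediate
20 | [2,4-bis(methoxymethoxy)phenyl]lithium | [Li]c1ccc(OCOC)cc1OCOC | intermediate
21 | 2-[2,4-bis(methoxymethoxy)phenyl]-4,4,5,5-tetramethyl-1,3,2-dioxaborolane | COCOc1ccc(B2OC(C)(C)C(C)(C)O2)c(OCOC)c1 | intermediate
22 | methyl 4-{[(tert-butyldiphenylsilyl)oxy]methyl}-2',4'-bis(methoxymethoxy)-3-{[4-(triisopropylsilyloxy)phenyl]ethynyl}biphenyl-2-carboxylate | COC(=O)c1c(-c2ccc(OCOC)cc2OCOC)ccc(CO[Si](c2ccccc2)(c2ccccc2)C(C)(C)C)c1C#Cc1ccc(O[Si](C(C)C)(C(C)C)C(C)C)cc1 | intermediate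
23 | 4-bromophenol | Oc1ccc(Br)cc1 | starting material
24 | (4-bromophenoxy)(tert-butyl)dimethylsilane | CC(C)(C)[Si](C)(C)Oc1ccc(Br)cc1 | intermediate
25 | [4-(tert-butyldimethylsilyloxy)phenyl]lithium | [Li]c1ccc(O[Si](C)(C)C(C)(C)C)cc1 | intermediate
26 | {4-{[(tert-butyldiphenylsilyl)oxy]methyl}-2',4'-bis(methoxymethoxy)-3-{[4-(triisopropylsilyloxy)phenyl]ethynyl}biphenyl-2-yl}[4-(tert-butyldimethylsilyloxy)phenyl]methanone | O=C(c1ccc(O[Si](C)(C)C(C)(C)C)cc1)c1c(-c2ccc(OCOC)cc2OCOC)ccc(CO[Si](c2ccccc2)(c2ccccc2)C(C)(C)C)c1C#Cc1ccc(O[Si](C(C)C)(C(C)C)C(C)C)cc1 | intermediate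
27 | {4-{[(tert-butyldiphenylsilyl)oxy]methyl}-2',4'-bis(methoxymethoxy)-3-{[4-(triisopropylsilyloxy)phenyl]ethynyl}biphenyl-2-yl}bis[4-(tert-butyldimethylsilyloxy)phenyl]methanol | OC(c1ccc(O[Si](C)(C)C(C)(C)C)cc1)(c1ccc(O[Si](C)(C)C(C)(C)C)cc1)c1c(-c2ccc(OCOC)cc2OCOC)ccc(CO[Si](c2ccccc2)(c2ccccc2)C(C)(C)C)c1C#Cc1ccc(O[Si](C(C)C)(C(C)C)C(C)C)cc1 | intermediate
28 | {4-(hydroxymethyl)-3-[(4-hydroxyphenyl)ethynyl]-2',4'-bis(methoxymethoxy)biphenyl-2-yl}bis(4-hydroxyphenyl)methanol | OC(c1ccc(O)cc1)(c1ccc(O)cc1)c1c(-c2ccc(OCOC)cc2OCOC)ccc(CO)c1C#Cc1ccc(O)cc1 | intermediate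
29 | 4-[{4-(hydroxymethyl)-3-[(4-hydroxyphenyl)ethynyl]-2',4'-bis(methoxymethoxy)biphenyl-2-yl}(4-hydroxyphenyl)methylidene]cyclohexa-2,5-dien-1-one | O=C1C=CC(=C(c2ccc(O)cc2)c2c(-c3ccc(OCOC)cc3OCOC)ccc(CO)c2C#Cc2ccc(O)cc2)C=C1 | intermediate
30 | selaginellin F, 4-[{2',4'-dihydroxy-4-(hydroxymethyl)-3-[(4-hydroxyphenyl)ethynyl]biphenyl-2-yl}(4-hydroxyphenyl)methylidene]cyclohexa-2,5-dien-1-one | O=C1C=CC(=C(c2ccc(O)cc2)c2c(-c3ccc(O)cc3O)ccc(CO)c2C#Cc2ccc(O)cc2)C=C1 | target

**Step count**

Total: 16 steps. Longest linear sequence: 11 steps (steps 3, 4, 5, 6, 7, 8, 9, 10, 13, 15, 16, from 4-iodophenol).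

**Steps most likely to fail**

Step 6 (key step). The aryllithium may be protonated by the amine or the solvent before carboxylation, the acetylide may add with incomplete preference for C6 over C1, the aryne may be consumed by oligomerisation, or the benzylic alkoxide may add to the new alkyne on long standing at room temperature. The fallback sets out from 3 and comes back at 15. It replaces the aryne by directed ortho-metalation below the temperature of LiCl loss and by a cross-coupling at the di-ortho-substituted carbon. Silylation of 3 (t-BuPh2SiCl, imidazole) gives tert-butyl{[2-chloro-4-(methoxymethoxy)phenyl]methoxy}diphenylsilane F1. Lithiation between Cl and OMOM with lithium 2,2,6,6-tetramethylpiperidide in THF at −78 °C gives [2-chloro-3-{[(tert-butyldiphenylsilyl)oxy]methyl}-6-(methoxymethoxy)phenyl]lithium F2, which is not isolated. Quenching with methyl chloroformate gives methyl 2-chloro-3-{[(tert-butyldiphenylsilyl)oxy]methyl}-6-(methoxymethoxy)benzoate F3. Copper-free Sonogashira coupling of this ester-activated aryl chloride with 8 (PdCl2(MeCN)2, XPhos, Cs2CO3, MeCN, 80 °C) then gives 15.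

Step 15. Attack at the ester carbonyl flanked by the alkynyl group and ring B may be too slow, the reaction may stall at the ketone, or the tertiary alkoxide may cyclise onto the alkyne on warming. The fallback sets out from 22 and comes back at 27, building C7 through the aldehyde oxidation level so that each aryl group is added to the most electrophilic carbonyl available. Reduction of 22 with i-Bu2AlH (CH2Cl2, −78 to 0 °C) gives {4-{[(tert-butyldiphenylsilyl)oxy]methyl}-2',4'-bis(methoxymethoxy)-3-{[4-(triisopropylsilyloxy)phenyl]ethynyl}biphenyl-2-yl}methanol F4. Dess–Martin oxidation gives 4-{[(tert-butyldiphenylsilyl)oxy]methyl}-2',4'-bis(methoxymethoxy)-3-{[4-(triisopropylsilyloxy)phenyl]ethynyl}biphenyl-2-carbaldehyde F5. Addition of 25 (1.2 equiv, THF, −78 °C) gives racemic {4-{[(tert-butyldiphenylsilyl)oxy]methyl}-2',4'-bis(methoxymethoxy)-3-{[4-(triisopropylsilyloxy)phenyl]ethynyl}biphenyl-2-yl}[4-(tert-butyldimethylsilyloxy)phenyl]methanol F6, whose stereocentre is removed at once. Dess–Martin oxidation gives ketone 26, now isolated, and a second addition of 25 in excess (THF, −78 to 0 °C) gives 27.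

Step 16. During the acid stage the freed ring B ortho hydroxyl may close onto the C7 cation, the formaldehyde equivalent released from the MOM groups may be captured by the electron-rich resorcinol ring, the alkyne may be hydrated, or acetal cleavage may stay incomplete. The fallback sets out from 17 (with 18 for ring B) and comes back at 30, using an all-silyl protecting-group plan so that the last step needs fluoride and only a weak acid. Silylation of 18 (i-Pr3SiCl, imidazole, DMF) gives 1-bromo-2,4-bis(triisopropylsilyloxy)benzene F7. Miyaura borylation (bis(pinacolato)diboron, PdCl2(dppf), KOAc, dioxane, 80 °C) gives 2-[2,4-bis(triisopropylsilyloxy)phenyl]-4,4,5,5-tetramethyl-1,3,2-dioxaborolane F8. Suzuki coupling with 17 under the conditions of step 13 gives methyl 4-{[(tert-butyldiphenylsilyl)oxy]methyl}-2',4'-bis(triisopropylsilyloxy)-3-{[4-(triisopropylsilyloxy)phenyl]ethynyl}biphenyl-2-carboxylate F9. Addition of 25 as in step 15 passes through {4-{[(tert-butyldiphenylsilyl)oxy]methyl}-2',4'-bis(triisopropylsilyloxy)-3-{[4-(triisopropylsilyloxy)phenyl]ethynyl}biphenyl-2-yl}[4-(tert-butyldimethylsilyloxy)phenyl]methanone F10, not isolated, and gives {4-{[(tert-butyldiphenylsilyl)oxy]methyl}-2',4'-bis(triisopropylsilyloxy)-3-{[4-(triisopropylsilyloxy)phenyl]ethynyl}biphenyl-2-yl}bis[4-(tert-butyldimethylsilyloxy)phenyl]methanol F11. Bu4NF buffered with AcOH in THF then removes all six silyl groups to give {2',4'-dihydroxy-4-(hydroxymethyl)-3-[(4-hydroxyphenyl)ethynyl]biphenyl-2-yl}bis(4-hydroxyphenyl)methanol F12, not isolated, which should lose water on work-up with dilute acetic acid to give 30.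

**Further compounds**

F1 | step 6 | tert-butyl{[2-chloro-4-(methoxymethoxy)phenyl]methoxy}diphenylsilane | COCOc1ccc(CO[Si](c2ccccc2)(c2ccccc2)C(C)(C)C)c(Cl)c1
F2 | step 6 | [2-chloro-3-{[(tert-butyldiphenylsilyl)oxy]methyl}-6-(methoxymethoxy)phenyl]lithium | [Li]c1c(OCOC)ccc(CO[Si](c2ccccc2)(c2ccccc2)C(C)(C)C)c1Cl
F3 | step 6 | methyl 2-chloro-3-{[(tert-butyldiphenylsilyl)oxy]methyl}-6-(methoxymethoxy)benzoate | COC(=O)c1c(OCOC)ccc(CO[Si](c2ccccc2)(c2ccccc2)C(C)(C)C)c1Cl
F4 | step 15 | {4-{[(tert-butyldiphenylsilyl)oxy]methyl}-2',4'-bis(methoxymethoxy)-3-{[4-(triisopropylsilyloxy)phenyl]ethynyl}biphenyl-2-yl}methanol | OCc1c(-c2ccc(OCOC)cc2OCOC)ccc(CO[Si](c2ccccc2)(c2ccccc2)C(C)(C)C)c1C#Cc1ccc(O[Si](C(C)C)(C(C)C)C(C)C)cc1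
F5 | step 15 | 4-{[(tert-butyldiphenylsilyl)oxy]methyl}-2',4'-bis(methoxymethoxy)-3-{[4-(triisopropylsilyloxy)phenyl]ethynyl}biphenyl-2-carbaldehyde | O=Cc1c(-c2ccc(OCOC)cc2OCOC)ccc(CO[Si](c2ccccc2)(c2ccccc2)C(C)(C)C)c1C#Cc1ccc(O[Si](C(C)C)(C(C)C)C(C)C)cc1
F6 | step 15 | racemic {4-{[(tert-butyldiphenylsilyl)oxy]methyl}-2',4'-bis(methoxymethoxy)-3-{[4-(triisopropylsilyloxy)phenyl]ethynyl}biphenyl-2-yl}[4-(tert-butyldimethylsilyloxy)phenyl]methanol | OC(c1ccc(O[Si](C)(C)C(C)(C)C)cc1)c1c(-c2ccc(OCOC)cc2OCOC)ccc(CO[Si](c2ccccc2)(c2ccccc2)C(C)(C)C)c1C#Cc1ccc(O[Si](C(C)C)(C(C)C)C(C)C)cc1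
F7 | step 16 | 1-bromo-2,4-bis(triisopropylsilyloxy)benzene | CC(C)[Si](Oc1ccc(Br)c(O[Si](C(C)C)(C(C)C)C(C)C)c1)(C(C)C)C(C)C
F8 | step 16 | 2-[2,4-bis(triisopropylsilyloxy)phenyl]-4,4,5,5-tetramethyl-1,3,2-dioxaborolane | CC(C)[Si](Oc1ccc(B2OC(C)(C)C(C)(C)O2)c(O[Si](C(C)C)(C(C)C)C(C)C)c1)(C(C)C)C(C)C
F9 | step 16 | methyl 4-{[(tert-butyldiphenylsilyl)oxy]methyl}-2',4'-bis(triisopropylsilyloxy)-3-{[4-(triisopropylsilyloxy)phenyl]ethynyl}biphenyl-2-carboxylate | COC(=O)c1c(-c2ccc(O[Si](C(C)C)(C(C)C)C(C)C)cc2O[Si](C(C)C)(C(C)C)C(C)C)ccc(CO[Si](c2ccccc2)(c2ccccc2)C(C)(C)C)c1C#Cc1ccc(O[Si](C(C)C)(C(C)C)C(C)C)cc1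
F10 | step 16 | {4-{[(tert-butyldiphenylsilyl)oxy]methyl}-2',4'-bis(triisopropylsilyloxy)-3-{[4-(triisopropylsilyloxy)phenyl]ethynyl}biphenyl-2-yl}[4-(tert-butyldimethylsilyloxy)phenyl]methanone | O=C(c1ccc(O[Si](C)(C)C(C)(C)C)cc1)c1c(-c2ccc(O[Si](C(C)C)(C(C)C)C(C)C)cc2O[Si](C(C)C)(C(C)C)C(C)C)ccc(CO[Si](c2ccccc2)(c2ccccc2)C(C)(C)C)c1C#Cc1ccc(O[Si](C(C)C)(C(C)C)C(C)C)cc1
F11 | step 16 | {4-{[(tert-butyldiphenylsilyl)oxy]methyl}-2',4'-bis(triisopropylsilyloxy)-3-{[4-(triisopropylsilyloxy)phenyl]ethynyl}biphenyl-2-yl}bis[4-(tert-butyldimethylsilyloxy)phenyl]methanol | OC(c1ccc(O[Si](C)(C)C(C)(C)C)cc1)(c1ccc(O[Si](C)(C)C(C)(C)C)cc1)c1c(-c2ccc(O[Si](C(C)C)(C(C)C)C(C)C)cc2O[Si](C(C)C)(C(C)C)C(C)C)ccc(CO[Si](c2ccccc2)(c2ccccc2)C(C)(C)C)c1C#Cc1ccc(O[Si](C(C)C)(C(C)C)C(C)C)cc1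
F12 | step 16 | {2',4'-dihydroxy-4-(hydroxymethyl)-3-[(4-hydroxyphenyl)ethynyl]biphenyl-2-yl}bis(4-hydroxyphenyl)methanol | OC(c1ccc(O)cc1)(c1ccc(O)cc1)c1c(-c2ccc(O)cc2O)ccc(CO)c1C#Cc1ccc(O)cc1
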